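## Retrosynthetic overview (isoflavone numbering)

- The target comes from its penta-O-benzyl ether by one global hydrogenolysis. Rings A and B are bought as arenes, and ring C is the only ring built, formed last.
- Ring C is opened at C4–C4a. This gives a (Z)-2-aryl-3-aryloxyacrylic acid, which closes by intramolecular Friedel–Crafts acylation.
- The strategy rests on ring A being 5,7-dioxygenated. In the open precursor it is the 3,5-bis(benzyloxy)phenyl ether of O1, so the two carbons ortho to O1 (future C4a and C8) are symmetry-equivalent. Each lies ortho to one benzyloxy group and para to the other.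
- O1–C2 comes from 3,5-bis(benzyloxy)phenol and an enol tosylate by addition–elimination. C2 comes from ethyl formate, and C3–C4 from ethyl bromoacetate by Pd-catalysed arylation of its zinc enolate.
- Ring B comes from isovanillin. Bromination at its C2 marks C3', Baeyer–Villiger oxidation turns CHO into the 2'-oxygen, and a B-alkyl Suzuki coupling brings in the side chain already O-benzylated.

Key step: step 13

Assumption: the 3-oxy-substituted acrylates of steps 9 to 13 are drawn as Z isomers (oxygen on future C2 cis to future C4). Any E isomer that forms is carried along, because the conditions of step 13 should interconvert the two.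

Abbreviation: ArB = 2,4-bis(benzyloxy)-3-(3-benzyloxy-3-methylbutyl)-5-methoxyphenyl (ring B).

## Route

Step 1
Reactants: 1 isovanillin (3-hydroxy-4-methoxybenzaldehyde)
Product: 2 2-bromo-3-hydroxy-4-methoxybenzaldehyde
Conditions: Br2, NaOAc, Fe powder (cat.), AcOH, rt
Reagents that add atoms: bromine, BrBr
Why: Electrophilic aromatic bromination directed by the free phenol, which for isovanillin under buffered conditions is well established to go to the ortho carbon between OH and CHO (future C3').

Step 2
Reactants: 2 2-bromo-3-hydroxy-4-methoxybenzaldehyde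
Product: 3 3-(benzyloxy)-2-bromo-4-methoxybenzaldehyde
Conditions: BnBr, K2CO3, DMF, 50 °C
Reagents that add atoms: benzyl bromide, BrCc1ccccc1
Why: Williamson ether synthesis on an acidic phenol, which also shields the ring from oxidation in the next step.

Step 3
Reactants: 3 3-(benzyloxy)-2-bromo-4-methoxybenzaldehyde
Product: 5 3-(benzyloxy)-2-bromo-4-methoxyphenol, via aryl formate 4 (not isolated)
Conditions: mCPBA, CH2Cl2, 0 °C to rt; then K2CO3 (cat.), MeOH, rt
Reagents that add atoms: mCPBA, O=C(OO)c1cccc(Cl)c1
Why: Baeyer–Villiger oxidation in which the aryl group, made electron-rich by the para methoxy group, migrates in preference to hydrogen, followed by transesterification of the formate to free the future 2'-oxygen.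

Step 4
Reactants: 5 3-(benzyloxy)-2-bromo-4-methoxyphenol
Product: 6 1,3-bis(benzyloxy)-2-bromo-4-methoxybenzene
Conditions: BnBr, K2CO3, DMF, 50 °C
Reagents that add atoms: benzyl bromide, BrCc1ccccc1
Why: Williamson ether synthesis, which leaves the methoxy group as the only permanent ether on ring B.

Step 5
Reactants: 7 2-methylbut-3-en-2-ol
Product: 8 benzyl 2-methylbut-3-en-2-yl ether
Conditions: NaH, BnBr, Bu4NI (cat.), THF/DMF, 0 °C to rt
Reagents that add atoms: benzyl bromide, BrCc1ccccc1
Why: Williamson benzylation of a small tertiary allylic alkoxide under iodide catalysis, so the difficult tertiary O-benzylation is done on a cheap C5 unit and not on an advanced intermediate.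

Step 6
Reactants: 8 benzyl 2-methylbut-3-en-2-yl ether; 6 1,3-bis(benzyloxy)-2-bromo-4-methoxybenzene
Product: 10 1,3-bis(benzyloxy)-2-(3-benzyloxy-3-methylbutyl)-4-methoxybenzene, via B-alkyl-9-BBN adduct 9 (not isolated)
Conditions: 9-BBN, THF, rt; then 6, Pd(OAc)2, SPhos, aq K3PO4, THF, 65 °C
Reagents that add atoms: none
Why: Anti-Markovnikov hydroboration puts boron on the terminal carbon of 8, and B-alkyl Suzuki–Miyaura coupling under a bulky electron-rich biarylphosphine, which speeds oxidative addition into the doubly ortho-substituted C–Br bond, joins the chain to C3'.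

Step 7
Reactants: 10 1,3-bis(benzyloxy)-2-(3-benzyloxy-3-methylbutyl)-4-methoxybenzene
Product: 11 2,4-bis(benzyloxy)-3-(3-benzyloxy-3-methylbutyl)-1-bromo-5-methoxybenzene
Conditions: NBS, MeCN, 0 °C, dark
Reagents that add atoms: N-bromosuccinimide, O=C1CCC(=O)N1Br
Why: Polar electrophilic aromatic bromination, in which the arenium ion from attack at C1' is stabilised by the oxygens on C2' and C4' whereas attack at C6' is helped only by the C5' methoxy oxygen and the alkyl group, so C1' should react as in other 1,2,4-trialkoxybenzenes.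

Step 8
Reactants: 11 ArB bromide; 12 ethyl bromoacetate
Product: 14 ethyl 2-ArB-acetate, via Reformatsky zinc reagent 13 (not isolated)
Conditions: Zn dust (TMSCl-activated), 12, THF, 40 °C; then 11, Pd2(dba)3, XPhos, THF, 65 °C
Reagents that add atoms: none
Why: Negishi-type palladium-catalysed α-arylation of a Reformatsky reagent, in which the neutral zinc enolate transmetalates to the arylpalladium bromide and reductive elimination forms C1'–C3 without strong base.

Step 9
Reactants: 14 ethyl 2-ArB-acetate; 15 ethyl formate
Product: 16 ethyl (Z)-2-ArB-3-hydroxyacrylate (chelated enol form of the α-formyl ester)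
Conditions: NaH, HCO2Et, EtOH (cat.), THF, 0 °C to rt; cold 1 M HCl work-up
Reagents that add atoms: none
Why: Crossed Claisen condensation in which only 14 can enolise, the formate is the more electrophilic ester, and deprotonation of the product drives the equilibrium, adding the future C2.

Step 10
Reactants: 16 ethyl (Z)-2-ArB-3-hydroxyacrylate
Product: 17 ethyl (Z)-2-ArB-3-(tosyloxy)acrylate
Conditions: TsCl, TMEDA, LiCl, MeCN, 0 °C
Reagents that add atoms: p-toluenesulfonyl chloride, Cc1ccc(S(=O)(=O)Cl)cc1
Why: Chelation-controlled enol O-sulfonylation, in which lithium ties the enolate oxygen to the ester carbonyl so that tosylation should fix the Z geometry.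

Step 11
Reactants: 17 ethyl (Z)-2-ArB-3-(tosyloxy)acrylate; 18 3,5-bis(benzyloxy)phenol
Product: 19 ethyl (Z)-3-[3,5-bis(benzyloxy)phenoxy]-2-ArB-acrylate
Conditions: Cs2CO3, MeCN, rt
Reagents that add atoms: none
Why: Nucleophilic vinylic substitution by addition–elimination, in which the phenoxide adds to the unhindered β-carbon (future C2) and the ester-stabilised carbanion expels the good nucleofuge tosylate quickly, so retention of the Z geometry is expected.

Step 12
Reactants: 19 ethyl (Z)-3-[3,5-bis(benzyloxy)phenoxy]-2-ArB-acrylate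
Product: 20 (Z)-3-[3,5-bis(benzyloxy)phenoxy]-2-ArB-acrylic acid
Conditions: LiOH, THF/H2O, rt to 40 °C; then 1 M HCl to pH 3, 0 °C
Reagents that add atoms: lithium hydroxide, [Li+].[OH-]
Why: Ester saponification as used for other 3-aryloxyacrylates, run without alcohol co-solvent so that no alkoxide can displace the aryloxy group at C2, with the carboxylate once formed switching off conjugate attack.

Step 13
Reactants: 20 (Z)-3-[3,5-bis(benzyloxy)phenoxy]-2-ArB-acrylic acid
Product: 22 5,7-bis(benzyloxy)-3-ArB-4H-chromen-4-one (penta-O-benzyl isoflavone), via mixed trifluoroacetic anhydride 21 (not isolated)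
Conditions: (CF3CO)2O (1.5 equiv), CH2Cl2 (0.02 M), 0 °C to rt
Reagents that add atoms: none
Why: Trifluoroacetic anhydride turns acid 20 into mixed anhydride 21, whose acyl carbon (future C4), as such or after ionisation to the acylium ion, is attacked by the ring A carbon ortho to O1 (future C4a), and loss of the proton from the arenium ion restores the arene and leaves the C4–C4a bond. This is an intramolecular Friedel–Crafts acylation, the reaction type by which 3-aryloxyacrylic acids are closed to chromones and 2-aryloxybenzoic acids to xanthones. Ring C closes in the 6-exo-trig mode at the anhydride carbonyl (6-exo-dig from the free acylium ion), and no stereocentre is formed. The only selectivity needed is the site on ring A, and it is secured by the mirror symmetry of the 3,5-bis(benzyloxy)phenoxy group: the two carbons ortho to O1 are identical, each is ortho to one and para to the other benzyloxy group, and the carbon between the benzyloxy groups lies para to O1 and cannot reach C4. Any E isomer should drain through the Z isomer, because the activated acid has ketene–oxocarbenium character (ArO+=CH–C(ArB)=C=O) and reversible protonation at C3 also frees rotation about C2–C3. The doubly activated ring needs no Lewis acid, and at high dilution the two equivalents of CF3CO2H stay at a level that the aryl benzyl ethers and the tert-alkyl benzyl ether should tolerate.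

Step 14
Reactants: 22 penta-O-benzyl isoflavone
Product: 23 5,7-dihydroxy-3-[2,4-dihydroxy-3-(3-hydroxy-3-methylbutyl)-5-methoxyphenyl]-4H-chromen-4-one (target)
Conditions: H2 (1 atm), Pd/C (10 wt %), THF/MeOH, rt, stopped when uptake ends
Reagents that add atoms: none
Why: Catalytic hydrogenolysis cleaves all five O–CH2Ph bonds, the tertiary ether at its benzylic carbon so that the quaternary C–O bond stays, in a neutral medium that should allow neither chroman formation nor, at 1 atm with monitoring, reduction of C2=C3.

## Compound list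

1 | isovanillin | COc1ccc(C=O)cc1O | starting material
2 | 2-bromo-3-hydroxy-4-methoxybenzaldehyde | COc1ccc(C=O)c(Br)c1O | intermediate
3 | 3-(benzyloxy)-2-bromo-4-methoxybenzaldehyde | COc1ccc(C=O)c(Br)c1OCc1ccccc1 | intermediate
4 | 3-(benzyloxy)-2-bromo-4-methoxyphenyl formate (not isolated) | COc1ccc(OC=O)c(Br)c1OCc1ccccc1 | intermediate
5 | 3-(benzyloxy)-2-bromo-4-methoxyphenol | COc1ccc(O)c(Br)c1OCc1ccccc1 | intermediate
6 | 1,3-bis(benzyloxy)-2-bromo-4-methoxybenzene | COc1ccc(OCc2ccccc2)c(Br)c1OCc1ccccc1 | intermediate
7 | 2-methylbut-3-en-2-ol | CC(C)(O)C=C | starting material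
8 | benzyl 2-methylbut-3-en-2-yl ether | CC(C)(C=C)OCc1ccccc1 | intermediate
9 | 9-(3-benzyloxy-3-methylbutyl)-9-borabicyclo[3.3.1]nonane (not isolated) | CC(C)(CCB1C2CCCC1CCC2)OCc1ccccc1 | intermediate
10 | 1,3-bis(benzyloxy)-2-(3-benzyloxy-3-methylbutyl)-4-methoxybenzene | COc1ccc(OCc2ccccc2)c(CCC(C)(C)OCc2ccccc2)c1OCc1ccccc1 | intermediate
11 | 2,4-bis(benzyloxy)-3-(3-benzyloxy-3-methylbutyl)-1-bromo-5-methoxybenzene | COc1cc(Br)c(OCc2ccccc2)c(CCC(C)(C)OCc2ccccc2)c1OCc1ccccc1 | intermediate
12 | ethyl bromoacetate | CCOC(=O)CBr | starting material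
13 | bromo(2-ethoxy-2-oxoethyl)zinc (not isolated) | CCOC(=O)C[Zn]Br | intermediate
14 | ethyl 2-[2,4-bis(benzyloxy)-3-(3-benzyloxy-3-methylbutyl)-5-methoxyphenyl]acetate | CCOC(=O)Cc1cc(OC)c(OCc2ccccc2)c(CCC(C)(C)OCc2ccccc2)c1OCc1ccccc1 | intermediate
15 | ethyl formate | CCOC=O | starting material
16 | ethyl (Z)-2-[2,4-bis(benzyloxy)-3-(3-benzyloxy-3-methylbutyl)-5-methoxyphenyl]-3-hydroxyacrylate | CCOC(=O)/C(=C\O)c1cc(OC)c(OCc2ccccc2)c(CCC(C)(C)OCc2ccccc2)c1OCc1ccccc1 | intermediate
17 | ethyl (Z)-2-[2,4-bis(benzyloxy)-3-(3-benzyloxy-3-methylbutyl)-5-methoxyphenyl]-3-(tosyloxy)acrylate | CCOC(=O)/C(=C\OS(=O)(=O)c1ccc(C)cc1)c1cc(OC)c(OCc2ccccc2)c(CCC(C)(C)OCc2ccccc2)c1OCc1ccccc1 | intermediate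
18 | 3,5-bis(benzyloxy)phenol | Oc1cc(OCc2ccccc2)cc(OCc2ccccc2)c1 | starting material
19 | ethyl (Z)-3-[3,5-bis(benzyloxy)phenoxy]-2-[2,4-bis(benzyloxy)-3-(3-benzyloxy-3-methylbutyl)-5-methoxyphenyl]acrylate | CCOC(=O)/C(=C\Oc1cc(OCc2ccccc2)cc(OCc2ccccc2)c1)c1cc(OC)c(OCc2ccccc2)c(CCC(C)(C)OCc2ccccc2)c1OCc1ccccc1 | intermediate
20 | (Z)-3-[3,5-bis(benzyloxy)phenoxy]-2-[2,4-bis(benzyloxy)-3-(3-benzyloxy-3-methylbutyl)-5-methoxyphenyl]acrylic acid | OC(=O)/C(=C\Oc1cc(OCc2ccccc2)cc(OCc2ccccc2)c1)c1cc(OC)c(OCc2ccccc2)c(CCC(C)(C)OCc2ccccc2)c1OCc1ccccc1 | intermediate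
21 | mixed anhydride of acid 20 with trifluoroacetic acid (not isolated) | FC(F)(F)C(=O)OC(=O)/C(=C\Oc1cc(OCc2ccccc2)cc(OCc2ccccc2)c1)c1cc(OC)c(OCc2ccccc2)c(CCC(C)(C)OCc2ccccc2)c1OCc1ccccc1 | intermediate
22 | 5,7-bis(benzyloxy)-3-[2,4-bis(benzyloxy)-3-(3-benzyloxy-3-methylbutyl)-5-methoxyphenyl]-4H-chromen-4-one | O=c1c(-c2cc(OC)c(OCc3ccccc3)c(CCC(C)(C)OCc3ccccc3)c2OCc2ccccc2)coc2cc(OCc3ccccc3)cc(OCc3ccccc3)c12 | intermediate
23 | 5,7-dihydroxy-3-[2,4-dihydroxy-3-(3-hydroxy-3-methylbutyl)-5-methoxyphenyl]-4H-chromen-4-one | COc1cc(-c2coc3cc(O)cc(O)c3c2=O)c(O)c(CCC(C)(C)O)c1O | target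

## Step count and risks

Total step count: 14. Longest linear sequence: 13 steps (steps 1–4 and 6–14, from isovanillin).

Steps most likely to fail:

1. **Step 13.**
   - **Risk:** The released acid may ionise the tertiary benzyl ether. The 2'-benzyloxy oxygen may capture the activated acyl group with loss of benzyl. Ring closure may also be too slow, because the β-aryloxy group tames the acyl electrophile.
   - **Fallback:** This sets out from 11 and returns at 22, with ring C preformed and C3–C1' made by cross-coupling. Bromide 11 would be borylated (B2pin2, PdCl2(dppf), KOAc, dioxane, 80 °C) to the ring B pinacol boronate F1. Commercial 1-[2,4-bis(benzyloxy)-6-hydroxyphenyl]ethanone would be condensed with N,N-dimethylformamide dimethyl acetal (toluene, 90 °C) to the enaminone F2. Iodine in CHCl3 would then iodinate and close it to 5,7-bis(benzyloxy)-3-iodochromone F3. Suzuki–Miyaura coupling of the two partners (Pd(PPh3)4, Na2CO3, DME/H2O, 80 °C) would give 22, and step 14 follows unchanged.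

2. **Step 11.**
   - **Risk:** The phenoxide may attack sulfur instead of the β-carbon, transferring the sulfonyl group and releasing the enolate.
   - **Fallback:** This sets out from 16 and returns at 19, using a leaving group that offers no second electrophilic centre. Enol 16 would be deoxychlorinated with Ph3PCl2 and Et3N in CH2Cl2, the reaction type that turns β-dicarbonyl enols into β-chloro enones. This gives ethyl (Z)-3-chloro-2-ArB-acrylate F4, for which an E/Z mixture would be acceptable. Its reaction with 18 and Cs2CO3 in DMF can then occur only at carbon and would give 19.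

3. **Step 6.**
   - **Risk:** Oxidative addition into the C–Br bond flanked by two benzyloxy groups may be slow, so that hydrodebromination and decay of the borane overtake the coupling.
   - **Fallback:** This sets out from 6 and returns at 10, using polar C–C bond formation. Bromine–lithium exchange (n-BuLi, THF, −78 °C), which is faster than benzylic deprotonation, would give [2,6-bis(benzyloxy)-3-methoxyphenyl]lithium F5. Alkylation at low temperature with prenyl bromide would give the 2-prenyl arene F6. Mukaiyama hydration (Co(acac)2, PhSiH3, O2, THF) would add water in the Markovnikov sense to give the tertiary alcohol F7. Williamson benzylation (KH, BnBr, Bu4NI, THF) would then give 10.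

## Further compounds

F1 | step 13 | 2-[2,4-bis(benzyloxy)-3-(3-benzyloxy-3-methylbutyl)-5-methoxyphenyl]-4,4,5,5-tetramethyl-1,3,2-dioxaborolane | COc1cc(B2OC(C)(C)C(C)(C)O2)c(OCc2ccccc2)c(CCC(C)(C)OCc2ccccc2)c1OCc1ccccc1
F2 | step 13 | (E)-1-[2,4-bis(benzyloxy)-6-hydroxyphenyl]-3-(dimethylamino)prop-2-en-1-one | CN(C)/C=C/C(=O)c1c(O)cc(OCc2ccccc2)cc1OCc1ccccc1
F3 | step 13 | 5,7-bis(benzyloxy)-3-iodo-4H-chromen-4-one | O=c1c(I)coc2cc(OCc3ccccc3)cc(OCc3ccccc3)c12
F4 | step 11 | ethyl (Z)-2-[2,4-bis(benzyloxy)-3-(3-benzyloxy-3-methylbutyl)-5-methoxyphenyl]-3-chloroacrylate | CCOC(=O)/C(=C\Cl)c1cc(OC)c(OCc2ccccc2)c(CCC(C)(C)OCc2ccccc2)c1OCc1ccccc1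
F5 | step 6 | [2,6-bis(benzyloxy)-3-methoxyphenyl]lithium | [Li]c1c(OCc2ccccc2)ccc(OC)c1OCc1ccccc1
F6 | step 6 | 1,3-bis(benzyloxy)-4-methoxy-2-(3-methylbut-2-en-1-yl)benzene | COc1ccc(OCc2ccccc2)c(CC=C(C)C)c1OCc1ccccc1
F7 | step 6 | 4-[2,6-bis(benzyloxy)-3-methoxyphenyl]-2-methylbutan-2-ol | COc1ccc(OCc2ccccc2)c(CCC(C)(C)O)c1OCc1ccccc1
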